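# Proposed synthesis of CNP0293054.1

## Structural features

The target is a p-menthane monocycle: a cyclohex-2-enone in which C1 carries the hydroxymethyl carbon C7, C2 is the ketone conjugated with the C1=C6 double bond, and C3, C4 and C5 form a contiguous stereotriad (3S,4R,5R). C3 bears a (2R,3R)-2,3-epoxy-2-methylbutanoate (the trans-dimethyl glycidate derived from angelic acid), C4 the isopropyl group (C8) and C5 an angelate. The C3 oxygen is trans to the isopropyl group, whereas the C5 oxygen is cis to it. The two stereocentres of the epoxy acyl group are remote from the ring and are best made separately and attached late. Fragile elements are the (Z)-enoate (isomerisation to tiglate under nucleophilic or basic catalysis), the glycidic ester, the epimerisable α-acyloxy ketone at C3 and the γ-acyloxy enone, which can lose carboxylic acid and aromatise to a cuminyl system. The real difficulty is the cis relation between the C5 oxygen and the C4 isopropyl group, a contra-steric arrangement, together with the need to tell four oxygens (C2, C3, C5, C7) apart. The key step exploits the fact that, once the ring is opened at C2–C3, C5 and C4 are the carbinol and allylic carbons of a homoallylic alcohol. The cis ring relation is then the anti relation of the chain C3–C4–C5–C6, which an (E)-γ-isopropylallyl boron reagent delivers through a chair, and the allyl shift leaves C3 as a vinyl carbon facing the C2 vinyl carbon.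

## Logic of the disconnections

25 is traced to 24 by cutting the O–Si bond at C7. The primary alcohol has to stay masked through two acylations and three oxidations, and one robust silyl ether does this for eleven steps. The forward removal must be neither basic (C3 epimerisation, enoate isomerisation) nor strongly acidic (oxirane).

24 is cut at the C3–O acyl bond into 22 and 15 (activated as 23). The oxirane stereocentres are remote from the ring, so a convergent, last-stage attachment exposes the epoxide to the fewest operations and removes five carbons and two stereocentres at once. The forward step must acylate a hindered α-hydroxy ketone without enolising C3 and without opening the oxirane.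

22 is taken back to 21 by returning the C2 carbonyl to an allylic hydroxyl, and 21 to 20 by removing both oxygens from the C2=C3 bond. Only C2 is allylic, so oxidation differentiates the diol without a protecting group. Syn dihydroxylation on the face opposite the C4 and C5 substituents puts the C3 oxygen trans to isopropyl. The demands are site selectivity among three double bonds and face selectivity.

20 is opened at C2=C3 to 19 (ring-closing metathesis retron). Both carbons are then terminal vinyl CH groups, and the ring problem becomes an acyclic one with two stereocentres. The forward step requires C5 and C2 to be cis on the C6=C1 double bond, tolerance of the enoate, and mild handling of a cyclohexadienyl ester.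

19 is cut at the C5–O acyl bond into 17 and 12. Acylating before ring closure means that the C5 hydroxyl never needs a protecting group and never competes with the later diol. The forward step must not isomerise the (Z)-acyl group.

17 is cut at C4–C5 into 7 and 11 (key disconnection). Both ring stereocentres that make up the difficult cis pair arise in one C–C bond formation from two achiral fragments holding all ten skeletal carbons. The forward step needs catalyst control of the aldehyde face, geometric purity of 11 (any Z isomer gives the syn product) and configurational integrity of 7, whose formyl group must remain cis to the vinyl group. A silyl ether was chosen for C7 in 7 because it is inert to the Brønsted acid catalyst and to every later step.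

7 is taken back through 6 (oxidation level) to 4 and 5 by cutting the C1–C2 bond as a cross-coupling, then to 2 by trans-hydrometalation and iodination of the alkyne, and to 1 by monoprotection. The geometry of the trisubstituted alkene is thus written by an anti addition across a symmetrical C4 alkyne. The forward demands are regiocontrol by the free hydroxyl and retention in the coupling. A boron-based vinyl donor avoids organotin waste.

11 is cut at C–B to 9 and 10, and 9 is returned to 8. The forward borylation must give the linear (E) isomer.

15 is returned to 14 (carboxyl to hydroxymethyl), 14 to 13 (reagent-controlled epoxidation of a Z allylic alcohol) and 13 to 12. Both acyl groups of the target thereby come from one starting material. The demand is the correct tartrate hand.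

## Other disconnections considered

Alternative 1: The cut reconnects C6 to C8 and C1 to the C2 oxygen, so the monocycle is seen as the product of a pinane ring opening. Forward, an acidic clay would ionise the C1–O bond of epoxy alcohol A2, the 2,3-epoxide (pinane numbering) of the 4-hydroxylated silyl ether of (1R,5S)-myrtenol A1, with both oxygens anti to the gem-dimethyl bridge. The cyclobutylcarbinyl cation breaks the C6–C8 bond, the C1=C6 double bond appears, and the C8 cation loses a proton to give diene diol A3.
- In its favour: the whole C10 skeleton with C7 and C8 and the configuration at C4 are bought with A1, no C–C bond has to be made, and the bicycle places the C3 oxygen trans to the future isopropyl group. The allylic C2 hydroxyl of A3 can be oxidised as in step 14.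
- Against it here: A3 has a bare methylene at C5. The angelate oxygen would have to be introduced late by allylic or γ-oxidation, cis to the adjacent C4 substituent and against the steric bias. The isopropenyl group must be hydrogenated without touching C1=C6, and cationic pinane openings invite ring contraction and hydration.
- Comparison: on skeleton and source of chirality this route is the better one (chiral pool, no bond construction). On C2 it is the equal of the chosen plan. On the decisive C4/C5 relation it is weaker, because the chosen step fixes that pair in the bond-forming event. The step count would be similar once C3 hydroxylation, hydrogenation and C5 oxidation are included.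

Alternative 2: The cut is the C3–C4 bond, made by [3,3] rearrangement. Forward, glycolate ester A4 (4-methoxybenzyl-protected glycolate of an enantiopure (E) secondary allylic alcohol) would be turned by a lithium amide and a silyl chloride into the chelated (Z)-silyl ketene acetal. This rearranges through a chair to acid A5, and the carbinol stereocentre is spent and reappears as C3 and C4.
- In its favour: an intramolecular closed transition state with enolate geometry fixed by chelation, and chirality transfer from an easily made alcohol. The syn open-chain pair is the required trans ring relation of C3 and C4. The C3 oxygen arrives already differentiated and the carboxyl is C2 at the correct oxidation level, so no dihydroxylation and no selective oxidation are needed. On these two points it is better than the chosen plan.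
- Against it here: C5 is untouched. The propenyl group would have to be cleaved to a C5 aldehyde and a C6 nucleophile added under control of C4 alone (Felkin and chelation models disagree, and a cis C4/C5 outcome is not assured). A C1/C7 unit must then be added to C2 and the trisubstituted C1=C6 bond closed.
- Comparison: mechanistically the two key steps are equals (six-membered chairs translating alkene geometry into configuration), and the rearrangement needs no chiral catalyst, which is an advantage. Structurally the chosen plan sets the pair containing the contra-steric C5 centre, and this route sets the easier pair. In step economy the chosen plan is ahead, since three further C–C bonds must follow A5.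

Alternative 3: The cut is the C5–O bond of the angelate with allylic transposition. Forward, a zerovalent palladium phosphine catalyst would ionise the allylic C1–O bond of vinyl epoxide A6 with inversion, 12 would protonate the alkoxide, and the carboxylate would attack C5 of the η3-allyl complex opposite to palladium. This gives the cis-1,4-hydroxy ester A7 with the C1=C6 bond and a free C2 hydroxyl.
- In its favour: the angelate enters as a nucleophile under neutral conditions without acyl activation, so the Z to E isomerisation that threatens step 11 cannot arise; here it is better than the chosen plan. The double inversion makes C5 a consequence of the epoxide configuration. All four oxygens are differentiated in A7, which is also better than diol 21.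
- Against it here: A6 must already contain C3, C4 and an epoxide syn to the isopropyl group, so the stereochemical problem is moved into the precursor. The carboxylate must attack next to the branched C4 on the isopropyl face, while attack at C1 or β-hydride loss would compete.
- Comparison: this step forms no C–C bond and no relation that is not already encoded, whereas the chosen step makes one C–C bond and two stereocentres from achiral partners. The endgame from A7 would be about as long as steps 14 to 16, an equal. The overall count would be higher because A6 must be built first.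

Key step: step 10

Remarks on the chemistry:
- Locants C1–C8 of the target are used for the same atoms in all intermediates.
- The allylboration product 17 has three C=C bonds (two vinyl groups and the trisubstituted alkene) and is therefore treated and named as a triene.
- The (S)-phosphoric acid in step 10 is chosen on the premise that the (R)-acid delivers allyl groups to the Re face of aromatic and α,β-unsaturated aldehydes; the Si face of 7 is the one required.
- The L-(+)-tartrate in step 8 is chosen by analogy with primary allylic alcohols, for which it makes the hydroxymethyl-bearing oxirane carbon S.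

## Route

Step 1
Reactants: 1 but-2-yne-1,4-diol
Product: 2 4-[(tert-butyldimethylsilyl)oxy]but-2-yn-1-ol
Conditions: TBSCl (1 equiv), imidazole, diol in threefold excess, THF/DMF, 0 °C to rt
Reagents that add atoms: tert-butyldimethylsilyl chloride CC(C)(C)[Si](C)(C)Cl
Why: Statistical monosilylation of a symmetrical diol (Corey silylation); the cheap diol in excess suppresses the bis-ether and is washed out with water.

Step 2
Reactants: 2 4-[(tert-butyldimethylsilyl)oxy]but-2-yn-1-ol
Product: 4 (2Z)-4-[(tert-butyldimethylsilyl)oxy]-3-iodobut-2-en-1-ol, via cyclic sodium alkenylalanate 3 (not isolated)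
Conditions: NaAlH2(OCH2CH2OMe)2, THF, 0 °C; EtOAc; then I2, THF, −78 °C to 0 °C; aqueous KNaC4H4O6 work-up
Reagents that add atoms: iodine II
Why: trans-Hydroalumination of a propargylic alcohol: the aluminium alkoxide delivers hydride to the proximal alkyne carbon and closes the five-membered alanate 3 with aluminium on the distal carbon, and iodinolysis with retention gives the (Z)-3-iodo allylic alcohol, so that the hydroxymethyl arm is cis to the future vinyl position.

Step 3
Reactants: 4 (2Z)-4-[(tert-butyldimethylsilyl)oxy]-3-iodobut-2-en-1-ol; 5 2-ethenyl-4,4,5,5-tetramethyl-1,3,2-dioxaborolane (vinylboronic acid pinacol ester)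
Product: 6 (2E)-3-{[(tert-butyldimethylsilyl)oxy]methyl}penta-2,4-dien-1-ol (hydroxymethyl arm cis to the vinyl group)
Conditions: Pd(PPh3)4 (3 mol %), K2CO3, THF/H2O, 65 °C
Reagents that add atoms: none
Why: Suzuki–Miyaura coupling of an alkenyl iodide with a vinylboronate under zerovalent palladium catalysis proceeds with retention of alkene geometry and avoids an organotin reagent.

Step 4
Reactants: 6 (2E)-3-{[(tert-butyldimethylsilyl)oxy]methyl}penta-2,4-dien-1-ol
Product: 7 (2E)-3-{[(tert-butyldimethylsilyl)oxy]methyl}penta-2,4-dienal
Conditions: activated MnO2 (excess), CH2Cl2, rt; used soon after filtration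
Reagents that add atoms: none
Why: Allylic oxidation with MnO2 is neutral and heterogeneous, which preserves the geometry of the trisubstituted alkene and the silyl ether; the open dienal should be favoured over its 2H-pyran valence isomer because that pyran would carry no substituent on its sp3 carbon.

Step 5
Reactants: 8 (2E)-4-methylpent-2-enal
Product: 9 (2E)-4-methylpent-2-en-1-ol
Conditions: NaBH4, CeCl3·7H2O, MeOH, 0 °C
Reagents that add atoms: none
Why: Luche reduction gives clean 1,2-reduction of the enal and leaves the (E)-alkene untouched.

Step 6
Reactants: 9 (2E)-4-methylpent-2-en-1-ol; 10 bis(pinacolato)diboron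
Product: 11 4,4,5,5-tetramethyl-2-[(2E)-4-methylpent-2-en-1-yl]-1,3,2-dioxaborolane
Conditions: Pd(MeCN)4(BF4)2 (5 mol %), DMSO/MeOH, 50 °C
Reagents that add atoms: none
Why: Palladium-catalysed borylation of an allylic alcohol with a diboron reagent runs through an η3-allyl palladium intermediate whose syn isopropyl form takes boron at the unsubstituted terminus, which should give the linear (E)-allylboronate.

Step 7
Reactants: 12 angelic acid [(2Z)-2-methylbut-2-enoic acid]
Product: 13 (2Z)-2-methylbut-2-en-1-ol
Conditions: LiAlH4, Et2O, 0 °C to rt
Reagents that add atoms: none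
Why: Hydride reduction of the carboxylic acid to the primary allylic alcohol; the trisubstituted double bond of a 2-alkyl-2-enoic acid is not reduced under these conditions and its Z geometry is retained.

Step 8
Reactants: 13 (2Z)-2-methylbut-2-en-1-ol
Product: 14 [(2S,3R)-2,3-dimethyloxiran-2-yl]methanol
Conditions: Ti(OiPr)4 (10 mol %), L-(+)-diisopropyl tartrate (12 mol %), tBuOOH, 4 Å MS, CH2Cl2, −20 °C; non-aqueous work-up
Reagents that add atoms: tert-butyl hydroperoxide CC(C)(C)OO
Why: Sharpless asymmetric epoxidation: the titanium tartrate complex binds the allylic alkoxide and the hydroperoxide and delivers oxygen to one alkene face (C2 becomes S, C3 becomes R), and the syn-stereospecific addition keeps the two methyl groups trans.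

Step 9
Reactants: 14 [(2S,3R)-2,3-dimethyloxiran-2-yl]methanol
Product: 15 (2R,3R)-2,3-dimethyloxirane-2-carboxylic acid
Conditions: TEMPO (20 mol %), PhI(OAc)2 (2.2 equiv), MeCN/H2O, rt
Reagents that add atoms: water O
Why: Oxoammonium-mediated oxidation of the primary alcohol through the aldehyde hydrate to the acid at near-neutral pH leaves the oxirane intact; the C2 descriptor changes from S to R only through the CIP priorities, not through any change in space.

Step 10
Reactants: 7 (2E)-3-{[(tert-butyldimethylsilyl)oxy]methyl}penta-2,4-dienal; 11 4,4,5,5-tetramethyl-2-[(2E)-4-methylpent-2-en-1-yl]-1,3,2-dioxaborolane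
Product: 17 (3E,5S,6S)-3-{[(tert-butyldimethylsilyl)oxy]methyl}-6-(propan-2-yl)octa-1,3,7-trien-5-ol (anti; octatriene C5 and C6 are ring C5 and C4), via pinacol borate ester 16 (not isolated)
Conditions: (S)-3,3'-bis(2,4,6-triisopropylphenyl)-1,1'-binaphthyl-2,2'-diyl hydrogen phosphate [(S)-TRIP] (5 mol %), 4 Å MS, toluene, −30 °C; aqueous NaHCO3 work-up
Reagents that add atoms: none
Why: Brønsted acid-catalysed allylboration through a closed transition state: the phosphoric acid hydrogen-bonds through P–OH to a boronate oxygen and through P=O to the formyl hydrogen of 7 while boron binds the carbonyl oxygen, so the C4–C5 bond forms in a six-membered chair and gives borate 16, which is hydrolysed on work-up. The closest known reaction type is the chiral phosphoric acid-catalysed crotylboration of aromatic and α,β-unsaturated aldehydes with (E)-crotyl pinacol boronates. No ring is closed; one skeletal bond is made, and the allyl shift turns the boron-bearing CH2 into the terminal carbon of the C4 vinyl group, whose inner carbon is C3. C5 is set by the catalyst, whose 2,4,6-triisopropylphenyl groups should leave only the Si face of the aldehyde open in the (S) series. C4 is set relative to C5 by the (E) geometry of 11, since the isopropyl group and the dienyl residue of the aldehyde both sit equatorial in the chair, which translates into the anti (5S,6S) pair and hence the cis ring relation. The step needs enantioface selectivity, simple diastereoselectivity and 1,2-addition only; these are secured by the catalyst, by the geometric purity of 11 and by the closed transition state, which can deliver carbon only to the carbonyl carbon. The uncatalysed addition of pinacol esters is slow at −30 °C, so a racemic background should be small, and the lower electrophilicity of the β,β-disubstituted dienal is offset by the acid activation and reaction time.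

Step 11
Reactants: 17 (3E,5S,6S)-3-{[(tert-butyldimethylsilyl)oxy]methyl}-6-(propan-2-yl)octa-1,3,7-trien-5-ol; 12 angelic acid
Product: 19 (3E,5S,6S)-3-{[(tert-butyldimethylsilyl)oxy]methyl}-6-(propan-2-yl)octa-1,3,7-trien-5-yl (2Z)-2-methylbut-2-enoate, via angelic 2,4,6-trichlorobenzoic mixed anhydride 18 (not isolated)
Conditions: 12, 2,4,6-trichlorobenzoyl chloride, Et3N, toluene, rt; then 17, 75 °C; no DMAP
Reagents that add atoms: none
Why: Acylation through a preformed mixed anhydride (Yamaguchi-type activation used without a nucleophilic catalyst): the alcohol attacks the less hindered angeloyl carbonyl, and leaving out DMAP removes the conjugate addition–elimination path that turns angelates into tiglates.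

Step 12
Reactants: 19 (3E,5S,6S)-3-{[(tert-butyldimethylsilyl)oxy]methyl}-6-(propan-2-yl)octa-1,3,7-trien-5-yl (2Z)-2-methylbut-2-enoate
Product: 20 (1S,6S)-3-{[(tert-butyldimethylsilyl)oxy]methyl}-6-(propan-2-yl)cyclohexa-2,4-dien-1-yl (2Z)-2-methylbut-2-enoate (isopropyl and acyloxy cis)
Conditions: second-generation Grubbs catalyst RuCl2(=CHPh)(H2IMes)(PCy3) (5 mol %), degassed CH2Cl2 (5 mM), 40 °C; ethyl vinyl ether quench, filtration through neutral alumina, used at once
Reagents that add atoms: none
Why: Ring-closing metathesis: the catalyst loads on the monosubstituted C4 vinyl group and closes onto the terminal double bond of the diene (six-membered ring, C2=C3 formed, ethene lost), while the trisubstituted C6=C1 bond and the electron-poor enoate are not engaged; the product is kept neutral and cold because a cyclohexadienyl ester can aromatise by loss of acid.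

Step 13
Reactants: 20 (1S,6S)-3-{[(tert-butyldimethylsilyl)oxy]methyl}-6-(propan-2-yl)cyclohexa-2,4-dien-1-yl (2Z)-2-methylbut-2-enoate
Product: 21 (1R,4R,5S,6S)-3-{[(tert-butyldimethylsilyl)oxy]methyl}-4,5-dihydroxy-6-(propan-2-yl)cyclohex-2-en-1-yl (2Z)-2-methylbut-2-enoate (ring C2 and C3 hydroxyls cis to each other and trans to isopropyl)
Conditions: OsO4 (2 mol %), N-methylmorpholine N-oxide (1.2 equiv), acetone/H2O, 0 °C; Na2SO3 quench
Reagents that add atoms: N-methylmorpholine N-oxide C[N+]1([O-])CCOCC1; water O
Why: Upjohn dihydroxylation: OsO4 should add suprafacially to the disubstituted C2=C3 bond, because the C1=C6 bond is deactivated by two allylic oxygens and the angelate double bond by its ester, and from the face opposite the C4 isopropyl and C5 acyloxy groups, which sets C3 as in the target.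

Step 14
Reactants: 21 (1R,4R,5S,6S)-3-{[(tert-butyldimethylsilyl)oxy]methyl}-4,5-dihydroxy-6-(propan-2-yl)cyclohex-2-en-1-yl (2Z)-2-methylbut-2-enoate
Product: 22 (1R,5S,6S)-3-{[(tert-butyldimethylsilyl)oxy]methyl}-5-hydroxy-4-oxo-6-(propan-2-yl)cyclohex-2-en-1-yl (2Z)-2-methylbut-2-enoate
Conditions: activated MnO2, CH2Cl2, rt
Reagents that add atoms: none
Why: MnO2 oxidises only the allylic C2 hydroxyl; the saturated C3 hydroxyl is untouched, so the diol is differentiated and the C2 stereocentre is removed.

Step 15
Reactants: 22 (1R,5S,6S)-3-{[(tert-butyldimethylsilyl)oxy]methyl}-5-hydroxy-4-oxo-6-(propan-2-yl)cyclohex-2-en-1-yl (2Z)-2-methylbut-2-enoate; 15 (2R,3R)-2,3-dimethyloxirane-2-carboxylic acid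
Product: 24 (1S,5R,6R)-3-{[(tert-butyldimethylsilyl)oxy]methyl}-5-{[(2Z)-2-methylbut-2-enoyl]oxy}-2-oxo-6-(propan-2-yl)cyclohex-3-en-1-yl (2R,3R)-2,3-dimethyloxirane-2-carboxylate, via epoxy acid 2,4,6-trichlorobenzoic mixed anhydride 23 (not isolated)
Conditions: 15, 2,4,6-trichlorobenzoyl chloride, Et3N, toluene, rt; then 22, DMAP, 0 °C to rt
Reagents that add atoms: none
Why: Yamaguchi esterification: DMAP transfers the less hindered aliphatic acyl group of 23 to the C3 hydroxyl; no bond to C3 or to the oxirane carbons is broken, so all stereocentres are retained, and a short reaction at low temperature limits enolisation towards C3.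

Step 16
Reactants: 24 (1S,5R,6R)-3-{[(tert-butyldimethylsilyl)oxy]methyl}-5-{[(2Z)-2-methylbut-2-enoyl]oxy}-2-oxo-6-(propan-2-yl)cyclohex-3-en-1-yl (2R,3R)-2,3-dimethyloxirane-2-carboxylate
Product: 25 (1S,5R,6R)-3-(hydroxymethyl)-5-{[(2Z)-2-methylbut-2-enoyl]oxy}-2-oxo-6-(propan-2-yl)cyclohex-3-en-1-yl (2R,3R)-2,3-dimethyloxirane-2-carboxylate (CNP0293054.1)
Conditions: HF·pyridine, pyridine, THF, 0 °C to rt
Reagents that add atoms: none
Why: Fluoride cleavage of the primary silyl ether; pyridine-buffered HF should be too weakly basic to epimerise C3 or isomerise the angelate and too weakly acidic to open the electron-poor glycidic ester.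

## Compound list

1 | but-2-yne-1,4-diol | OCC#CCO | starting material
2 | 4-[(tert-butyldimethylsilyl)oxy]but-2-yn-1-ol | OCC#CCO[Si](C)(C)C(C)(C)C | intermediate
3 | cyclic sodium alkenylalanate (sodium 2,2-bis(2-methoxyethoxy)-3-{[(tert-butyldimethylsilyl)oxy]methyl}-2,5-dihydro-1,2-oxaaluminol-2-uide) | [Na+].COCCO[Al-]1(OCCOC)OCC=C1CO[Si](C)(C)C(C)(C)C | intermediate
4 | (2Z)-4-[(tert-butyldimethylsilyl)oxy]-3-iodobut-2-en-1-ol | OC/C=C(\I)CO[Si](C)(C)C(C)(C)C | intermediate
5 | 2-ethenyl-4,4,5,5-tetramethyl-1,3,2-dioxaborolane | C=CB1OC(C)(C)C(C)(C)O1 | starting material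
6 | (2E)-3-{[(tert-butyldimethylsilyl)oxy]methyl}penta-2,4-dien-1-ol | OC/C=C(\C=C)CO[Si](C)(C)C(C)(C)C | intermediate
7 | (2E)-3-{[(tert-butyldimethylsilyl)oxy]methyl}penta-2,4-dienal | O=C/C=C(\C=C)CO[Si](C)(C)C(C)(C)C | intermediate
8 | (2E)-4-methylpent-2-enal | CC(C)/C=C/C=O | starting material
9 | (2E)-4-methylpent-2-en-1-ol | CC(C)/C=C/CO | intermediate
10 | bis(pinacolato)diboron | CC1(C)OB(OC1(C)C)B1OC(C)(C)C(C)(C)O1 | starting material
11 | 4,4,5,5-tetramethyl-2-[(2E)-4-methylpent-2-en-1-yl]-1,3,2-dioxaborolane | CC(C)/C=C/CB1OC(C)(C)C(C)(C)O1 | intermediate
12 | angelic acid, (2Z)-2-methylbut-2-enoic acid | C/C=C(/C)C(=O)O | starting material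
13 | (2Z)-2-methylbut-2-en-1-ol | C/C=C(/C)CO | intermediate
14 | [(2S,3R)-2,3-dimethyloxiran-2-yl]methanol | OC[C@]1(C)O[C@@H]1C | intermediate
15 | (2R,3R)-2,3-dimethyloxirane-2-carboxylic acid | OC(=O)[C@]1(C)O[C@@H]1C | intermediate
16 | 2-{[(3E,5S,6S)-3-{[(tert-butyldimethylsilyl)oxy]methyl}-6-(propan-2-yl)octa-1,3,7-trien-5-yl]oxy}-4,4,5,5-tetramethyl-1,3,2-dioxaborolane | C=C[C@@H]([C@H](OB1OC(C)(C)C(C)(C)O1)/C=C(\C=C)CO[Si](C)(C)C(C)(C)C)C(C)C | intermediate
17 | (3E,5S,6S)-3-{[(tert-butyldimethylsilyl)oxy]methyl}-6-(propan-2-yl)octa-1,3,7-trien-5-ol | C=C[C@@H]([C@H](O)/C=C(\C=C)CO[Si](C)(C)C(C)(C)C)C(C)C | intermediate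
18 | (2Z)-2-methylbut-2-enoic 2,4,6-trichlorobenzoic anhydride | C/C=C(/C)C(=O)OC(=O)c1c(Cl)cc(Cl)cc1Cl | intermediate
19 | (3E,5S,6S)-3-{[(tert-butyldimethylsilyl)oxy]methyl}-6-(propan-2-yl)octa-1,3,7-trien-5-yl (2Z)-2-methylbut-2-enoate | C=C[C@@H]([C@H](OC(=O)/C(C)=C\C)/C=C(\C=C)CO[Si](C)(C)C(C)(C)C)C(C)C | intermediate
20 | (1S,6S)-3-{[(tert-butyldimethylsilyl)oxy]methyl}-6-(propan-2-yl)cyclohexa-2,4-dien-1-yl (2Z)-2-methylbut-2-enoate | C/C=C(/C)C(=O)O[C@@H]1C=C(CO[Si](C)(C)C(C)(C)C)C=C[C@@H]1C(C)C | intermediate
21 | (1R,4R,5S,6S)-3-{[(tert-butyldimethylsilyl)oxy]methyl}-4,5-dihydroxy-6-(propan-2-yl)cyclohex-2-en-1-yl (2Z)-2-methylbut-2-enoate | C/C=C(/C)C(=O)O[C@@H]1C=C(CO[Si](C)(C)C(C)(C)C)[C@@H](O)[C@@H](O)[C@@H]1C(C)C | intermediate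
22 | (1R,5S,6S)-3-{[(tert-butyldimethylsilyl)oxy]methyl}-5-hydroxy-4-oxo-6-(propan-2-yl)cyclohex-2-en-1-yl (2Z)-2-methylbut-2-enoate | C/C=C(/C)C(=O)O[C@@H]1C=C(CO[Si](C)(C)C(C)(C)C)C(=O)[C@@H](O)[C@@H]1C(C)C | intermediate
23 | (2R,3R)-2,3-dimethyloxirane-2-carboxylic 2,4,6-trichlorobenzoic anhydride | O=C(OC(=O)[C@]1(C)O[C@@H]1C)c1c(Cl)cc(Cl)cc1Cl | intermediate
24 | (1S,5R,6R)-3-{[(tert-butyldimethylsilyl)oxy]methyl}-5-{[(2Z)-2-methylbut-2-enoyl]oxy}-2-oxo-6-(propan-2-yl)cyclohex-3-en-1-yl (2R,3R)-2,3-dimethyloxirane-2-carboxylate | C/C=C(/C)C(=O)O[C@@H]1C=C(CO[Si](C)(C)C(C)(C)C)C(=O)[C@@H](OC(=O)[C@]2(C)O[C@@H]2C)[C@@H]1C(C)C | intermediate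
25 | (1S,5R,6R)-3-(hydroxymethyl)-5-{[(2Z)-2-methylbut-2-enoyl]oxy}-2-oxo-6-(propan-2-yl)cyclohex-3-en-1-yl (2R,3R)-2,3-dimethyloxirane-2-carboxylate | C/C=C(/C)C(=O)O[C@@H]1C=C(CO)C(=O)[C@@H](OC(=O)[C@]2(C)O[C@@H]2C)[C@@H]1C(C)C | target

## Step count and risk assessment

Total step count: 16. Longest linear sequence: 11 steps (steps 1–4 and 10–16, from 1 to 25). The boronate (steps 5–6) and the epoxy acid (steps 7–9) are side branches.

Least certain steps:

Step 10 (key step). The addition may be slow, because a β,β-disubstituted dienal meets a γ-isopropyl boronate. Warming to compensate would let the uncatalysed, racemic pathway compete and lower the enantiomeric purity. Acid-mediated geometrical isomerisation of the dienal would place the C2 vinyl group trans to C5 and make ring closure impossible, and any Z boronate is translated into the syn diastereomer. Fallback, from 9 and 7 back to 17, by a chromium-mediated asymmetric allylation (Nozaki–Hiyama–Kishi type) instead of a boron chair: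
- 9 is converted with PBr3 in Et2O at 0 °C into (2E)-1-bromo-4-methylpent-2-ene F1.
- F1 and 7 are combined with catalytic CrCl2, Mn powder, Me3SiCl and a chiral carbazole bis(oxazoline) ligand in THF. γ-Substituted allylchromium reagents add anti whatever the halide geometry, so this should give the trimethylsilyl ether of the anti homoallylic alcohol F2.
- K2CO3 in MeOH at 0 °C then returns 17.

Step 13. Osmylation may take place at the C1=C6 or the angelate double bond, or continue to a second dihydroxylation once the conjugation is broken. Fallback, from 20 back to 22, by electrophilic oxygen transfer and substitution instead of a [3+2] addition: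
- 20 is epoxidised with dimethyldioxirane in acetone at −20 °C. This reagent responds more strongly to the inductive deactivation of the other two double bonds, and it should attack anti to isopropyl to give the 2,3-epoxide F3.
- F3 is hydrolysed in buffered aqueous THF at the allylic carbon C2 to the trans-2,3-diol F4, whose C3 oxygen keeps the configuration set by the epoxidation.
- MnO2 oxidises the allylic C2 hydroxyl of F4 to 22; the configuration at C2 is irrelevant.

Step 15. Acylation of a hindered, hydrogen-bonded α-ketol with a hindered acid may be slow enough for base-mediated enolisation towards C3 (epimerisation or ketol shift), or acyl transfer from the aryl carbonyl of the mixed anhydride, to compete. Fallback, from 21 back to 24, by acylating before the ketone exists: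
- 21 is silylated at the allylic C2 hydroxyl, which is remote from the isopropyl group (Et3SiCl, 2,6-lutidine, CH2Cl2, −78 °C), to give the C2 triethylsilyl ether F5.
- F5 is acylated with 23 and DMAP to the C3 epoxy ester F6.
- HF·pyridine at −20 °C removes the secondary triethylsilyl group faster than the primary tert-butyldimethylsilyl group and gives the C2 alcohol F7.
- F7 is oxidised at once with buffered Dess–Martin periodinane to 24, before acyl migration between the cis oxygens can occur.

Step 11. The heated acylation may isomerise the Z acyl group to the tiglate or degrade the dienyl carbinol. Fallback, from 17 back to 19, by building the Z double bond after the ester bond: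
- 17 is esterified at 0 °C with 2-[bis(2,2,2-trifluoroethoxy)phosphoryl]propanoic acid (DCC, catalytic DMAP) to the phosphonate ester F8.
- Still–Gennari olefination of F8 with acetaldehyde (KN(SiMe3)2, 18-crown-6, THF, −78 °C) should give the (Z)-2-methylbut-2-enoate 19.

Step 6. The direct borylation of the free alcohol may stall, or may give protodeboronation and erosion of the E geometry. Fallback, from 9 back to 11, by prior activation of the hydroxyl:
- 9 is acetylated (Ac2O, pyridine) to (2E)-4-methylpent-2-en-1-yl acetate F9.
- F9 undergoes Miyaura borylation with 10 and Pd(dba)2 in DMSO at 50 °C to give 11.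

## Further compounds

F1 | step 10 | (2E)-1-bromo-4-methylpent-2-ene | CC(C)/C=C/CBr
F2 | step 10 | trimethylsilyl ether of 17, (3E,5S,6S)-3-{[(tert-butyldimethylsilyl)oxy]methyl}-6-(propan-2-yl)-5-[(trimethylsilyl)oxy]octa-1,3,7-triene | C=C[C@@H]([C@H](O[Si](C)(C)C)/C=C(\C=C)CO[Si](C)(C)C(C)(C)C)C(C)C
F3 | step 13 | 2,3-epoxide of 20 (ring locants of the target; oxirane oxygen trans to the C4 isopropyl and C5 acyloxy groups) | C/C=C(/C)C(=O)O[C@@H]1C=C(CO[Si](C)(C)C(C)(C)C)[C@H]2O[C@H]2[C@@H]1C(C)C
F4 | step 13 | trans-2,3-diol, C2 epimer of 21 (C2 hydroxyl cis to isopropyl, C3 hydroxyl trans to isopropyl) | C/C=C(/C)C(=O)O[C@@H]1C=C(CO[Si](C)(C)C(C)(C)C)[C@H](O)[C@@H](O)[C@@H]1C(C)C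
F5 | step 15 | C2 triethylsilyl ether of 21 | C/C=C(/C)C(=O)O[C@@H]1C=C(CO[Si](C)(C)C(C)(C)C)[C@@H](O[Si](CC)(CC)CC)[C@@H](O)[C@@H]1C(C)C
F6 | step 15 | C3 (2R,3R)-2,3-dimethyloxirane-2-carboxylate of F5 | C/C=C(/C)C(=O)O[C@@H]1C=C(CO[Si](C)(C)C(C)(C)C)[C@@H](O[Si](CC)(CC)CC)[C@@H](OC(=O)[C@]2(C)O[C@@H]2C)[C@@H]1C(C)C
F7 | step 15 | C2 alcohol, 2-hydroxy analogue of 24 (C2 hydroxyl cis to the C3 ester) | C/C=C(/C)C(=O)O[C@@H]1C=C(CO[Si](C)(C)C(C)(C)C)[C@@H](O)[C@@H](OC(=O)[C@]2(C)O[C@@H]2C)[C@@H]1C(C)C
F8 | step 11 | (3E,5S,6S)-3-{[(tert-butyldimethylsilyl)oxy]methyl}-6-(propan-2-yl)octa-1,3,7-trien-5-yl 2-[bis(2,2,2-trifluoroethoxy)phosphoryl]propanoate (epimers at the phosphonate-bearing carbon) | C=C[C@@H]([C@H](OC(=O)C(C)P(=O)(OCC(F)(F)F)OCC(F)(F)F)/C=C(\C=C)CO[Si](C)(C)C(C)(C)C)C(C)C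
F9 | step 6 | (2E)-4-methylpent-2-en-1-yl acetate | CC(C)/C=C/COC(C)=O
A1 | alternative 1 | (1R,5S)-myrtenol, [(1R,5S)-6,6-dimethylbicyclo[3.1.1]hept-2-en-2-yl]methanol | C1[C@H]2C(CO)=CC[C@@H]1C2(C)C
A2 | alternative 1 | 10-[(tert-butyldiphenylsilyl)oxy]-2,3-epoxypinan-4-ol (pinane numbering; oxirane and hydroxyl anti to the gem-dimethyl bridge) | C1[C@H]2[C@@]3(CO[Si](c4ccccc4)(c4ccccc4)C(C)(C)C)O[C@H]3[C@@H](O)[C@@H]1C2(C)C
A3 | alternative 1 | 7-[(tert-butyldiphenylsilyl)oxy]-p-mentha-6,8-diene-2,3-diol (2,3-cis diol, C3 hydroxyl trans to the C4 isopropenyl group) | C1C=C(CO[Si](c2ccccc2)(c2ccccc2)C(C)(C)C)[C@@H](O)[C@@H](O)[C@@H]1C(C)=C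
A4 | alternative 2 | (2S,3E)-5-methylhex-3-en-2-yl [(4-methoxybenzyl)oxy]acetate | C[C@H](OC(=O)COCc1ccc(OC)cc1)/C=C/C(C)C
A5 | alternative 2 | (2S,3R,4E)-2-[(4-methoxybenzyl)oxy]-3-(propan-2-yl)hex-4-enoic acid | OC(=O)[C@@H](OCc1ccc(OC)cc1)[C@@H](/C=C/C)C(C)C
A6 | alternative 3 | 1,2-epoxy-7-[(tert-butyldimethylsilyl)oxy]-3-[(triethylsilyl)oxy]-p-menth-5-ene (target locants; oxirane cis to the C4 isopropyl group, C3 silyloxy trans to it) | C1=C[C@]2(CO[Si](C)(C)C(C)(C)C)O[C@@H]2[C@@H](O[Si](CC)(CC)CC)[C@@H]1C(C)C
A7 | alternative 3 | cis-1,4-hydroxy angelate: 7-[(tert-butyldimethylsilyl)oxy]-2-hydroxy-3-[(triethylsilyl)oxy]-p-menth-1(6)-en-5-yl (2Z)-2-methylbut-2-enoate (target locants) | C/C=C(/C)C(=O)O[C@@H]1C=C(CO[Si](C)(C)C(C)(C)C)[C@H](O)[C@@H](O[Si](CC)(CC)CC)[C@@H]1C(C)C
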